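**No constants.** I hold no rate constant for these flasks, so I work from the readings of the earlier runs.

| flask | X | J | remark | time |
|---|---|---|---|---|
| maple | 1 M | 5 mM | run made earlier |  |
| ash | 0.67 M | 5 mM | run made earlier |  |
| larch | 1.5 M | 5 mM | run made earlier |  |
| cedar | 1 M | 10 mM | run made earlier |  |
| Saturday's | 1.0 M (fed, over 32.0 min) | 5.0 mM | a stirred flask in which X is dosed at a steady rate over 32.0 min without added volume, worked up at 40 min | 40 min |
| Tuesday's | 1.0 M | 5.0 mM | one stirred flow tank at steady state, fed with the mixture as stated, mean residence time 40 min |  |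
| Thursday's | 1.0 M | 5.0 mM | a closed flask charged with all of it at once and left for 40 min | 40 min |

| run | time / min | Z / % |
|---|---|---|
| maple | 6.00 | 10.7 |
| maple | 12.0 | 19.1 |
| maple | 20.0 | 26.5 |
| maple | 25.0 | 30.4 |
| maple | 30.0 | 33.7 |
| maple | 40.0 | 37.9 |
| ash | 3.00 | 7.0 |
| ash | 10.0 | 20.2 |
| ash | 15.0 | 27.6 |
| ash | 25.0 | 38.5 |
| ash | 40.0 | 46.8 |
| ash | 50.0 | 50.6 |
| larch | 8.00 | 10.6 |
| larch | 15.0 | 16.8 |
| larch | 25.0 | 23.1 |
| larch | 30.0 | 25.7 |
| larch | 40.0 | 28.8 |
| larch | 50.0 | 31.0 |
| cedar | 4.00 | 14.7 |
| cedar | 8.00 | 25.7 |
| cedar | 15.0 | 40.1 |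
| cedar | 25.0 | 51.4 |
| cedar | 50.0 | 57.7 |

(readings scatter by 0.3 percentage points)

- the stated concentrations are those of everything mixed, before any reaction; amounts are the same in each set-up
- the feed brings no volume worth counting
- the earlier runs were made in a closed, stirred flask

- the set-up with the highest amount of Z at the outlet or at the end, in percent of the X put in ("none" if the first two lie within 2 percentage points) (Saturday's / Tuesday's / Thursday's / none)
- amount of Z at the outlet or at the end, in percent of the X put in, Saturday's
- amount of Z at the outlet or at the end, in percent of the X put in, Tuesday's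
- amount of Z at the outlet or at the end, in percent of the X put in, Thursday's

**Ash and maple.** At 40 min the ash run stands at 46.8% and the maple run at 37.9%, with equal J but 0.67 M against 1 M of X. From ash to maple, the concentration of Z gained per concentration of X added on top of the charge, at equal J and equal time, is 19.8%; I call this the slice yield, a marginal yield. From maple to larch it is 10.6%. At that time maple stands lower than ash, in percent of its own charge, because its top slice returns less than ash's whole charge does.

**Where X goes.** Late on, cedar, with twice the J, adds 6.3 percentage points in 25.0 min, while maple adds 4.2 points in 10.0 min, so over these two spans cedar gains less per minute than maple. I read this, together with the slice yield falling from 19.8% to 10.6%, as X leaving by a second path that grows with X, rather than as J fading. Thursday's repeats the charge of maple, so I put it at 37.9%, and I put the feed and the tank, which I expect to hold X low, between that and ash's 46.8%, less whatever X they leave unused. I name no clear winner.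

**The forecast.** It gives 28% for Saturday's, 26% for Tuesday's and 38% for Thursday's, with Thursday's best, reasoning “so J must be dying”. My reckoning differs on the feed and the tank.

**The flasks.** Saturday's gives 39.1%, Tuesday's 40.1% and Thursday's 37.7%, so the first two lie within 2 points and the answer is none.

    X + J ⇌ D (K = 3.30 L mol⁻¹, k = 16.0 L mol⁻¹ min⁻¹)
    D ⇌ L (K = 2.20, k = 7.70 min⁻¹)
    L → J + Z (k = 190 min⁻¹)
    2 X → E (k = 0.0480 L mol⁻¹ min⁻¹)
    X + L ⇌ G, settled at all times (K = 0.570 L mol⁻¹)

**Slices again.** Tuesday's tank holds X at 0.285 M, and Saturday's X peaks at 0.409 M, lower than ash's charge. Thursday's slice above ash comes to 19.2%. A neighbour of Thursday's charged with 0.25 M of X gives 66.7% at 40 min, and the slice from it up to ash is 35.0%.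

All runs were computed on assumed constants; noise was put on by code.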